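**Plan**

Numbering: labdane numbers for C1–C14 (ring C = C8, C9, C11, C12, C13, C14); ring D = O13, C13, C14, C15, C16, C17 (bears CH3), C18, C19 (OCH2); O15 is a temporary oxygen on C15.
Retrosynthesis: with C19 as a lactone carbonyl and the alkene moved to C15=C16, ring D is the [3,3] product of a six-membered ketene acetal (C19, O13, C13, C14, C15, O15) carrying an (E)-propenyl group on C15, so C17–C18 is cut first.
Further cuts: C18=C19 (methylenation of a 13,15-carbonate), C19–O (carbonate from the 13,15-diol), C15–C16 (propenyl addition to a C15 aldehyde) and C8–C14 (radical cyclisation of a larixol-derived vinyl sulfone).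
Forward: rings A and B come with (+)-larixol; ring C closes by hydrogen-atom-transfer radical cyclisation; ring D arises by expanding the dioxane from six to eight atoms; then C15=C16 is hydrogenated, C17=C18 introduced, C19=O reduced to CH2 and O6 unmasked.
Stereochemistry: C5, C6, C9, C10 and C13 are those of larixol; C8 and C14 come from the chair radical cyclisation on the α face of C8; C15 (temporary) from chelate-controlled addition; the ring alkenes are Z because the ring allows nothing else.

Key step: step 10

Remark: carbanions, enolates, alkoxides, radicals and oxocarbenium ions formed in a flask are treated as reactive forms of the numbered substrate; covalent intermediates formed with a reagent are numbered.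

**Route**

Step 1
Reactants: 1 (+)-larixol
Product: 2 6-O-TBS-larixol
Conditions: TBSCl, imidazole, DMAP (cat.), DMF, 50 °C
Reagents that add atoms: tert-butyldimethylsilyl chloride, CC(C)(C)[Si](C)(C)Cl
Why: Silyl ether formation should be selective for the secondary equatorial 6α-hydroxyl over the tertiary allylic 13-hydroxyl, which must stay free to direct step 2 and later become O13 of ring D.

Step 2
Reactants: 2 6-O-TBS-larixol
Product: 3 14,15-epoxide (C14 epimers)
Conditions: VO(acac)2 (cat.), t-BuOOH, CH2Cl2, 0 °C to rt
Reagents that add atoms: tert-butyl hydroperoxide, CC(C)(C)OO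
Why: Hydroxyl-directed vanadium-catalysed epoxidation should deliver oxygen only to the vinyl group next to the free 13-OH and leave the undirected 8-methylidene group untouched, so the acceptor is built without exposing the diene to a metathesis catalyst; the C14 mixture is erased in step 4.

Step 3
Reactants: 3 14,15-epoxide
Product: 4 15-phenylsulfonyl-13,14-diol (C14 epimers)
Conditions: PhSO2Na, NH4Cl, DMF/H2O, 80 °C
Reagents that add atoms: sodium benzenesulfinate, [Na+].[O-]S(=O)c1ccccc1
Why: SN2 opening of the terminal epoxide by the sulfur end of the sulfinate at unhindered C15 should give the β-hydroxy sulfone under buffered conditions that avoid Payne rearrangement and spare the silyl ether.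

Step 4
Reactants: 4 15-phenylsulfonyl-13,14-diol
Product: 6 (E)-vinyl sulfone, via C14 mesylate 5 (not isolated)
Conditions: MsCl, Et3N, CH2Cl2, 0 °C to rt
Reagents that add atoms: none
Why: Mesylation of the secondary C14 hydroxyl followed by E1cB elimination through the α-sulfonyl carbanion should give the (E)-γ-hydroxy vinyl sulfone, the tertiary 13-OH being too hindered to be sulfonylated.

Step 5
Reactants: 6 (E)-vinyl sulfone
Product: 7 tricyclic sulfone
Conditions: Fe(acac)3 (30 mol %), PhSiH3, EtOH/(CH2OH)2 (5:1), 60 °C
Reagents that add atoms: none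
Why: Iron-hydride hydrogen-atom transfer to the 8-methylidene group gives the tertiary C8 radical, which should add 6-exo-trig to C14 of the vinyl sulfone (intramolecular reductive Giese-type olefin coupling); C14 bonds to the α face of C8, anti to the axial C10 methyl, through a chair with the sulfonylvinyl terminus equatorial, which sets the 8β-methyl and 14α-H (trans B/C fusion) and leaves the C13 methyl axial and the hydroxyl equatorial.

Step 6
Reactants: 7 tricyclic sulfone
Product: 8 13-hydroxy C15 aldehyde
Conditions: n-BuLi (2.2 equiv), THF, −78 °C; Me3SiOOSiMe3; AcOH quench at −78 °C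
Reagents that add atoms: bis(trimethylsilyl) peroxide, C[Si](C)(C)OO[Si](C)(C)C
Why: Oxidative desulfonylation: the α-sulfonyl carbanion formed beside the O13 alkoxide is oxygenated by the silyl peroxide and the α-silyloxy sulfone collapses to the aldehyde with loss of sulfinate; the cold quench should keep the β-hydroxy aldehyde from retro-aldol opening, and the equatorial formyl group is the stable C14 configuration.

Step 7
Reactants: 8 13-hydroxy C15 aldehyde; 9 (E)-1-bromopropene
Product: 12 (15R)-13,15-diol, via (E)-1-propenyllithium 10 (not isolated), via (E)-1-propenylmagnesium bromide 11 (not isolated)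
Conditions: 9, t-BuLi (2 equiv), Et2O, −78 °C; MgBr2·OEt2, −78 to 0 °C; then 8, CH2Cl2/Et2O, −78 °C
Reagents that add atoms: none
Why: Chelation-controlled Grignard addition: the magnesium alkoxide of O13 ties the aldehyde oxygen into a six-membered chelate whose β face is blocked by the axial methyls on C13 and C8, so the propenyl group (E geometry retained from lithium–bromine exchange) should enter from the α face and end equatorial, with H15 syn to the C13 methyl (15R).

Step 8
Reactants: 12 (15R)-13,15-diol; 13 1,1'-carbonyldiimidazole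
Product: 15 13,15-cyclic carbonate, via O15 imidazole-1-carboxylate 14 (not isolated)
Conditions: CDI, THF, rt; then NaH, 0 °C to rt
Reagents that add atoms: none
Why: Carbonate formation: the secondary allylic O15 is acylated by CDI and the tertiary O13 alkoxide then closes the six-membered ring on the acyl imidazole, so the hindered C13–O–C19 link is made by acyl substitution at C19 and never by substitution at C13.

Step 9
Reactants: 15 13,15-cyclic carbonate; 16 dimethyltitanocene Cp2TiMe2
Product: 17 2-methylene-1,3-dioxane (ketene acetal)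
Conditions: Cp2TiMe2, toluene/THF, pyridine (1%), 65 °C, dark; filtration through basic alumina, used crude
Reagents that add atoms: none
Why: Petasis methylenation: thermally generated Cp2Ti=CH2 should convert the carbonate carbonyl into the exocyclic C19=C18H2 group, as known for vinyl-substituted cyclic carbonates, at a temperature below that needed for rearrangement of this conformationally restrained ketene acetal.

Step 10
Reactants: 17 2-methylene-1,3-dioxane (ketene acetal)
Product: 18 ring D lactone with Z-C15=C16
Conditions: o-xylene, 140 °C, sealed base-washed tube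
Reagents that add atoms: none
Why: Heating should set off a concerted suprafacial [3,3] shift in which C18 of the ketene acetal bonds to C17 of the propenyl group while the C15–O15 bond breaks and O15 becomes the lactone carbonyl oxygen (Claisen rearrangement in its ring-expanding form, known for vinyl-substituted 2-methylene-1,3-dioxanes, which give eight-membered unsaturated lactones). Ring D is thus closed by a two-atom ring expansion of the six-membered dioxane through a bicyclo[3.3.1]-like array with a chair-shaped pericyclic ring, not by end-to-end cyclisation, and it is driven by formation of the ester carbonyl. Because the trans fusion to ring C forbids a chair flip, the dioxane reaches the reactive shape by tipping O15 to the β face (boat), which turns the equatorial propenyl group of the 15R epimer pseudoaxial on the α face, away from the axial C13 methyl; the 15S epimer could only react with its allyl unit pressed against that methyl, which is why step 7 is run under chelate control. The new C15=C16 bond can only be Z inside the eight-membered ring (C14 sits inside the chair), and the single new stereocentre C17 is fixed by suprafacial transfer from C15 with the E-methyl pseudoequatorial, although it is erased in step 12. The selectivity needed is [3,3] shift over ionisation of the allylic C15–O15 bond and over hydrolysis of the ketene acetal, secured by the neutral, base-washed, anhydrous medium and by the ring that holds C17 over C18.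

Step 11
Reactants: 18 ring D lactone with Z-C15=C16
Product: 19 saturated ring D lactone
Conditions: H2 (1 atm), 10% Pd/C, EtOAc, rt
Reagents that add atoms: none
Why: Heterogeneous catalytic hydrogenation should saturate the cis-disubstituted C15=C16 alkene without touching the lactone or the silyl ether.

Step 12
Reactants: 19 saturated ring D lactone
Product: 22 C17=C18 enoate lactone, via C18 phenylselanyl lactone 20 (not isolated), via selenoxide 21 (not isolated)
Conditions: LiN(i-Pr)2, THF, −78 °C; PhSeBr; then AcOH, 30% H2O2, 0 °C to rt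
Reagents that add atoms: none
Why: α-Selenenylation of the lactone enolate anti to the C17 methyl, then oxidation and selenoxide syn-elimination, should remove H17 and H18 (C17 is the only β-carbon bearing hydrogen), erase C17 and give the ring-cis (Z) trisubstituted enoate, the only geometry the eight-membered ring allows.

Step 13
Reactants: 22 C17=C18 enoate lactone
Product: 24 C19 acetoxy ether (C19 epimers), via diisobutylaluminium hemiacetal 23 (not isolated)
Conditions: i-Bu2AlH, CH2Cl2, −78 °C; then pyridine, DMAP, Ac2O, −78 to −20 °C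
Reagents that add atoms: acetic anhydride, CC(=O)OC(C)=O
Why: Reductive acetylation: 1,2-hydride addition to the enoate carbonyl gives an aluminium hemiacetal that is acetylated in situ before the eight-membered lactol can open to the hydroxy enal.

Step 14
Reactants: 24 C19 acetoxy ether
Product: 25 6-O-TBS ether of the target
Conditions: Et3SiH, BF3·OEt2, CH2Cl2, −78 °C
Reagents that add atoms: none
Why: Ionisation of the acetate gives an allyl-stabilised oxocarbenium ion that should take hydride from Et3SiH at C19, the carbon next to oxygen (ionic hydrogenation with Ferrier-type regioselectivity), leaving the C17=C18 alkene in place.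

Step 15
Reactants: 25 6-O-TBS ether of the target
Product: 26 target CNP0179324.1
Conditions: n-Bu4NF, THF, 50 °C
Reagents that add atoms: none
Why: Fluoride-mediated desilylation should free the 6α-hydroxyl; no other group in the molecule responds to fluoride.

**Compound list**

1 | (+)-larixol (6α,13-dihydroxy labdane with 8-methylidene and 13-vinyl groups) | O[C@@](C=C)(C)CC[C@@H]1[C@@]2(C)CCCC(C)(C)[C@@H]2[C@@H](O)CC1=C | starting material
2 | 6-O-TBS-larixol | O[C@@](C=C)(C)CC[C@@H]1[C@@]2(C)CCCC(C)(C)[C@@H]2[C@@H](O[Si](C)(C)C(C)(C)C)CC1=C | intermediate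
3 | 14,15-epoxide of 2 (C14 epimers) | O[C@@](C3CO3)(C)CC[C@@H]1[C@@]2(C)CCCC(C)(C)[C@@H]2[C@@H](O[Si](C)(C)C(C)(C)C)CC1=C | intermediate
4 | 15-phenylsulfonyl-13,14-diol (C14 epimers) | O[C@@](C(O)CS(=O)(=O)c3ccccc3)(C)CC[C@@H]1[C@@]2(C)CCCC(C)(C)[C@@H]2[C@@H](O[Si](C)(C)C(C)(C)C)CC1=C | intermediate
5 | C14 mesylate of 4 | O[C@@](C(OS(C)(=O)=O)CS(=O)(=O)c3ccccc3)(C)CC[C@@H]1[C@@]2(C)CCCC(C)(C)[C@@H]2[C@@H](O[Si](C)(C)C(C)(C)C)CC1=C | intermediate
6 | (E)-C14=C15 vinyl phenyl sulfone with free 13-OH and 8-methylidene | O[C@@](/C=C/S(=O)(=O)c3ccccc3)(C)CC[C@@H]1[C@@]2(C)CCCC(C)(C)[C@@H]2[C@@H](O[Si](C)(C)C(C)(C)C)CC1=C | intermediate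
7 | tricyclic sulfone (8β-methyl, 14α-H, C15H2SO2Ph equatorial, 13α-OH) | O[C@@]2(C)CC[C@@H]3[C@@]4(C)CCCC(C)(C)[C@@H]4[C@@H](O[Si](C)(C)C(C)(C)C)C[C@@]3(C)[C@@H]2CS(=O)(=O)c1ccccc1 | intermediate
8 | 13-hydroxy C15 aldehyde (formyl equatorial on C14) | O[C@@]2(C)CC[C@@H]3[C@@]4(C)CCCC(C)(C)[C@@H]4[C@@H](O[Si](C)(C)C(C)(C)C)C[C@@]3(C)[C@@H]2C=O | intermediate
9 | (E)-1-bromopropene | C/C=C/Br | starting material
10 | (E)-1-propenyllithium | C/C=C/[Li] | intermediate
11 | (E)-1-propenylmagnesium bromide | C/C=C/[Mg]Br | intermediate
12 | (15R)-13,15-diol with (E)-propenyl on C15 (H15 syn to the C13 methyl) | O[C@@]2(C)CC[C@@H]3[C@@]4(C)CCCC(C)(C)[C@@H]4[C@@H](O[Si](C)(C)C(C)(C)C)C[C@@]3(C)[C@@H]2[C@@H](/C=C/C)O | intermediate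
13 | 1,1'-carbonyldiimidazole | O=C(n1ccnc1)n1ccnc1 | starting material
14 | O15 imidazole-1-carboxylate of 12 | O[C@@]2(C)CC[C@@H]3[C@@]4(C)CCCC(C)(C)[C@@H]4[C@@H](O[Si](C)(C)C(C)(C)C)C[C@@]3(C)[C@@H]2[C@@H](/C=C/C)OC(=O)n1ccnc1 | intermediate
15 | 13,15-cyclic carbonate (trans-fused, propenyl equatorial) | O=C1O[C@@]2(C)CC[C@@H]3[C@@]4(C)CCCC(C)(C)[C@@H]4[C@@H](O[Si](C)(C)C(C)(C)C)C[C@@]3(C)[C@@H]2[C@@H](/C=C/C)O1 | intermediate
16 | dimethyltitanocene Cp2TiMe2 | C[Ti](C)(C1C=CC=C1)C1C=CC=C1 | starting material
17 | 13,15-O-(ethene-1,1-diyl) ketene acetal, 15R, (E)-propenyl equatorial on the chair | C=C1O[C@@]2(C)CC[C@@H]3[C@@]4(C)CCCC(C)(C)[C@@H]4[C@@H](O[Si](C)(C)C(C)(C)C)C[C@@]3(C)[C@@H]2[C@@H](/C=C/C)O1 | intermediate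
18 | ring D lactone, Z-C15=C16, C17 methyl as drawn | O=C1O[C@@]2(C)CC[C@@H]3[C@@]4(C)CCCC(C)(C)[C@@H]4[C@@H](O[Si](C)(C)C(C)(C)C)C[C@@]3(C)[C@@H]2/C=C\[C@H](C)C1 | intermediate
19 | saturated ring D lactone | O=C1O[C@@]2(C)CC[C@@H]3[C@@]4(C)CCCC(C)(C)[C@@H]4[C@@H](O[Si](C)(C)C(C)(C)C)C[C@@]3(C)[C@@H]2CC[C@H](C)C1 | intermediate
20 | C18 phenylselanyl lactone (Se trans to the C17 methyl) | O=C1O[C@@]2(C)CC[C@@H]3[C@@]4(C)CCCC(C)(C)[C@@H]4[C@@H](O[Si](C)(C)C(C)(C)C)C[C@@]3(C)[C@@H]2CC[C@H](C)[C@H]1[Se]c5ccccc5 | intermediate
21 | selenoxide of 20 (Se epimers) | O=C1O[C@@]2(C)CC[C@@H]3[C@@]4(C)CCCC(C)(C)[C@@H]4[C@@H](O[Si](C)(C)C(C)(C)C)C[C@@]3(C)[C@@H]2CC[C@H](C)[C@H]1[Se](=O)c5ccccc5 | intermediate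
22 | ring D (Z)-C17=C18 enoate lactone | C/C1=C/C(=O)O[C@@]2(C)CC[C@@H]3[C@@]4(C)CCCC(C)(C)[C@@H]4[C@@H](O[Si](C)(C)C(C)(C)C)C[C@@]3(C)[C@@H]2CC1 | intermediate
23 | diisobutylaluminium hemiacetal at C19 (C19 epimers) | C/C1=C/C(O[Al](CC(C)C)CC(C)C)O[C@@]2(C)CC[C@@H]3[C@@]4(C)CCCC(C)(C)[C@@H]4[C@@H](O[Si](C)(C)C(C)(C)C)C[C@@]3(C)[C@@H]2CC1 | intermediate
24 | C19 acetoxy ether (C19 epimers) | C/C1=C/C(OC(C)=O)O[C@@]2(C)CC[C@@H]3[C@@]4(C)CCCC(C)(C)[C@@H]4[C@@H](O[Si](C)(C)C(C)(C)C)C[C@@]3(C)[C@@H]2CC1 | intermediate
25 | 6-O-TBS ether of the target | C/C1=C/CO[C@@]2(C)CC[C@@H]3[C@@]4(C)CCCC(C)(C)[C@@H]4[C@@H](O[Si](C)(C)C(C)(C)C)C[C@@]3(C)[C@@H]2CC1 | intermediate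
26 | CNP0179324.1 | C/C1=C/CO[C@@]2(C)CC[C@@H]3[C@@]4(C)CCCC(C)(C)[C@@H]4[C@@H](O)C[C@@]3(C)[C@@H]2CC1 | target

**Step count and risks**

Total steps: 15. Longest linear sequence: 15 steps (1 to 26).

Steps most likely to fail:

Step 10. The boat-type reorganisation that the trans-fused ketene acetal needs may raise the barrier enough for ionisation of the allylic C15–O15 bond, or hydrolysis by adventitious water, to outrun the [3,3] shift. Fallback: setting out from aldehyde 8, Wittig methylenation with Ph3P=CH2 would give the 14-vinyl carbinol F1. Acylation of the tertiary O13 with (R)-3-methylpent-4-enoyl chloride (Et3N, DMAP, toluene, 80 °C) would give the diene ester F2. Ring-closing metathesis with the second-generation Grubbs catalyst (H2IMes)(PCy3)Cl2Ru=CHPh would then close ring D at C15=C16 and come back to the route at lactone 18.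

Step 7. Chelate control may erode, or the basic alkenyl reagent may deprotonate the hindered β-hydroxy aldehyde and trigger retro-aldol opening of ring C, giving 15-epimer mixtures that cannot all reach the reactive conformation of step 10. Fallback: setting out from 8, addition of the smaller and less basic 1-propynylmagnesium bromide CH3C≡CMgBr under the same magnesium chelate would give the propargylic diol F3. Hydroxyl-directed trans-hydroalumination with NaAlH2(OCH2CH2OCH3)2 in THF would then create the E alkene and come back to the route at diol 12.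

Step 6. Oxygen transfer to the hindered dianion may be incomplete, so that unreacted carbanion attacks the freshly released aldehyde, and the lithium aldolate may undergo retro-aldol cleavage on warming. Fallback: setting out from sulfone 7, the dianion would be borylated with i-PrOBpin to the α-sulfonyl boronate F4. Oxidation with NaBO3·4H2O in THF/H2O would turn C–B into C–O, and the α-hydroxy sulfone would lose benzenesulfinate under buffered conditions with no carbanion present, coming back to the route at aldehyde 8.

**Further compounds**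

F1 | step 10 | 14-vinyl carbinol (C15 methylidene in place of the formyl oxygen of 8) | O[C@@]2(C)CC[C@@H]3[C@@]4(C)CCCC(C)(C)[C@@H]4[C@@H](O[Si](C)(C)C(C)(C)C)C[C@@]3(C)[C@@H]2C=C
F2 | step 10 | O13 (R)-3-methylpent-4-enoate of F1 (diene ester) | C=C[C@H](C)CC(=O)O[C@@]2(C)CC[C@@H]3[C@@]4(C)CCCC(C)(C)[C@@H]4[C@@H](O[Si](C)(C)C(C)(C)C)C[C@@]3(C)[C@@H]2C=C
F3 | step 7 | (15S)-13,15-diol with 1-propynyl on C15 (propargylic diol) | O[C@@]2(C)CC[C@@H]3[C@@]4(C)CCCC(C)(C)[C@@H]4[C@@H](O[Si](C)(C)C(C)(C)C)C[C@@]3(C)[C@@H]2[C@@H](C#CC)O
F4 | step 6 | C15 pinacol boronate of sulfone 7 (α-sulfonyl boronate, C15 epimers) | O[C@@]2(C)CC[C@@H]3[C@@]4(C)CCCC(C)(C)[C@@H]4[C@@H](O[Si](C)(C)C(C)(C)C)C[C@@]3(C)[C@@H]2C(B5OC(C)(C)C(C)(C)O5)S(=O)(=O)c1ccccc1
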